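The delta flask cannot make more product than its partner charge of 25.0 mM, since each product takes up one partner. That charge is half of its substrate and so less than the substrate, which makes partner the limiting reagent there. The question is how far below that ceiling it stops.

| flask | substrate | partner | free catalyst | time |
|---|---|---|---|---|
| eta | 50.0 mM | 75.0 mM | 2.50 mM |  |
| beta | 50.0 mM | 110 mM | 2.50 mM |  |
| gamma | 75.0 mM | 75.0 mM | 2.50 mM |  |
| delta | 50.0 mM | 25.0 mM | 5.00 mM | 40 min |

| run | time / min | [product] / mM |
|---|---|---|
| eta run | 1.6 | 0 |
| eta run | 2.7 | 0.6 |
| eta run | 4.7 | 0.5 |
| eta run | 8.0 | 1.8 |
| eta run | 14 | 2.9 |
| eta run | 23 | 5.2 |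
| eta run | 40 | 11.7 |
| beta run | 1.6 | 0.2 |
| beta run | 2.7 | 0.7 |
| beta run | 4.7 | 0.7 |
| beta run | 8.0 | 1.1 |
| beta run | 14 | 2.2 |
| beta run | 23 | 4.4 |
| beta run | 40 | 11.1 |
| gamma run | 1.6 | 0 |
| gamma run | 2.7 | 0.6 |
| gamma run | 4.7 | 0.6 |
| gamma run | 8.0 | 1.9 |
| gamma run | 14 | 4.0 |
| gamma run | 23 | 9.0 |
| gamma run | 40 | 14.7 |

(readings scatter by 0.3 mM)

- Overall: substrate + partner -> product, with free catalyst as catalyst.
- Constant volume, constant temperature.
- Bound and free are read together.
- An order is taken over about fifteen percent of the charge, up and down.

1. the power of [substrate] that the first rate follows, about the charge of the eta run; measure it at two percent of substrate made into product (one fixed amount of product, the same in the runs compared)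
2. the power of [partner] that the first rate follows, about the charge of the eta run; measure it at two percent of substrate made into product
3. product in the delta run at 40 min, as a share of the substrate charged

We build our own estimate for delta one process at a time. With the main step alone, we take the early rate of the eta run, 0.207 mM min⁻¹, and scale it by catalyst. Over 40 min this gives 16.6 mM.

Next comes the partner's brake. The readings at the middle times of beta, summed and divided by those of eta, give a power of c(partner) of −0.656. This is a rough reading, taken at equal times over a wide step and not at the fixed product asked for. On that reading less partner speeds delta, to a reckoned start of 0.852 mM min⁻¹, and the product reckoned at that rate, 34.1 mM, overshoots the ceiling.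

Then comes the rest. Eta's late rate, 0.382 mM min⁻¹, is faster than its early one. If the brake is easing, c(partner) fell by a factor of 2.54 between those stretches. Making product can account for a factor of 1.18 at most, so we suppose that partner also fades by itself, in proportion to what is there, at 0.0381 min⁻¹.

Dividing the product rate by the sum of the product rate and the fade rate removes time. The result is the partner share, the part of the partner that ends as product: 47.2 % at delta's charge. Taking that share as lasting through the run, our estimate is 23.6 % of the substrate.

The forecast gives 0.6 for substrate, −0.4 for partner and 32 % for delta, which is more than our figure. It read the rising curves differently from us: “product seems to promote the reaction”, or catalyst is being released.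

    free catalyst + substrate → catalyst-substrate complex (10.56 L mol⁻¹ min⁻¹)
    catalyst-substrate complex + partner → loaded catalyst (266.4 L mol⁻¹ min⁻¹)
    loaded catalyst → product + free catalyst (3.216 min⁻¹)
    free catalyst + partner ⇌ idle catalyst-reagent complex, settled at all times (132.0 L mol⁻¹)
    partner → lost reagent (0.07620 min⁻¹)

The simulation gives 0.66 for substrate and −0.55 for partner, below the forecast's partner figure. In the delta flask, the catalyst cycle and the loss of partner to lost reagent ran side by side from the start, and at 40 min product stood at 27.5 % of the substrate, which is 55.0 % of the partner charged, against the 47.2 % we reckoned from the start and took as lasting. In the beta flask, the same division, made with its simulated early rate of 0.15 mM min⁻¹ and its partner charge, gives an early share of 3.49 %, and that share did not last there: product reached a quarter of the substrate at 44.4 min, which is 11.4 % of its partner charge.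

All runs come from a simulation for substances that don't exist, noise included.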